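**Retrosynthetic overview**

1. Locants: ring C1 (side chain), C2 (CH2), C3 (Cl), C4 (C(CH3)OH), C5 (OAc), C6 (O-angeloyl); side chain C7(=CH2)–C8(O-angeloyl)–C9–C10(OH)–C11(CH3)2OH. The trans-diaxial C3–Cl/C4–OH pair beside C5–O is read as a C3–C4 epoxide opened by chloride, and that as a 2-cyclohexenol (C5–OH, C3=C4).
2. Key disconnection: the only carbocycle (C1–C6) is closed last, at its most hindered bond C4–C5, by addition of a C4 alkenylchromium to a C5 aldehyde. The feature that allows this is the (Z)-C3=C4 iodoalkene: C2 and iodine are cis, so C4 reaches C5 across the chain C4=C3–C2–C1–C6–C5.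
3. The open-chain precursor is built around two rings that are not in the target. The dioxolane of D-glyceraldehyde acetonide steers C6 and C1, and its extra carbon is later cut off to unveil the C5 aldehyde. An α-methylene-γ-butyrolactone (O6–C8(=O)–C7–C1–C6), made by indium allylation, fixes C1/C6 cis; its reduction and allylation at C8 free exactly the two hydroxyls (O6, O8) that carry the angelates.
4. After ring closure, C5 is set by oxidation and Luche reduction, C4 and C3 by hydroxyl-directed epoxidation and diaxial chloride opening, the C5 acetate by selective acetylation, and C10 by a final asymmetric dihydroxylation of the prenyl end.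
5. Ring order: dioxolane (bought) → lactone (step 6, opened in steps 7–8) → dioxolane excised (step 11) → cyclohexene (step 12) → epoxide (step 15, opened in step 16).

Key step: step 12

Remark: 7 is taken as the commercial (R)-aldehyde (or freshly made from 1,2:5,6-di-O-isopropylidene-D-mannitol); 5 is racemic at its carbinol carbon, which becomes sp2 in step 5; lactol 10 is an anomeric mixture.

**Route**

Step 1
Reactants: 1 3-[(tert-butyldimethylsilyl)oxy]propanal
Product: 2 tert-butyl{[(3Z)-4-iodopent-3-en-1-yl]oxy}dimethylsilane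
Conditions: EtPPh3I, n-BuLi, THF, 0 °C → rt; I2, −78 °C; NaHMDS, −78 → −20 °C; then 1, −78 °C → rt
Reagents that add atoms: ethyltriphenylphosphonium iodide, CC[P+](c1ccccc1)(c1ccccc1)c1ccccc1.[I-]; iodine, II
Why: Stork–Zhao-type Wittig olefination, in which the α-iodo ylide Ph3P=C(I)CH3 reacts under kinetic control through the cis-oxaphosphetane and should give the (Z)-iodoalkene (C2 and iodine cis on C3=C4), the geometry that later permits ring closure.

Step 2
Reactants: 2 tert-butyl{[(3Z)-4-iodopent-3-en-1-yl]oxy}dimethylsilane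
Product: 3 (3Z)-4-iodopent-3-en-1-ol
Conditions: CSA (cat.), MeOH, 0 °C → rt
Reagents that add atoms: none
Why: Acid-catalysed methanolysis of a primary silyl ether (desilylation), to which the alkenyl iodide is inert.

Step 3
Reactants: 3 (3Z)-4-iodopent-3-en-1-ol
Product: 4 (3Z)-4-iodopent-3-enal
Conditions: Dess–Martin periodinane, pyridine, CH2Cl2, 0 °C; used at once
Reagents that add atoms: none
Why: Dess–Martin oxidation under pyridine buffering gives the β,γ-unsaturated aldehyde without a base strong enough to move the double bond into conjugation.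

Step 4
Reactants: 4 (3Z)-4-iodopent-3-enal
Product: 5 methyl (5Z)-3-hydroxy-6-iodo-2-methylidenehept-5-enoate (racemic)
Conditions: i-Bu2AlH, HMPA, THF, 0 °C; methyl propiolate, 0 °C; then 4, 0 °C → rt; aq. Rochelle salt
Reagents that add atoms: methyl propiolate, C#CC(=O)OC
Why: Morita–Baylis–Hillman-type vinylalumination, in which conjugate hydroalumination of the propiolate gives an α-aluminoacrylate that adds to the aldehyde quickly at 0 °C, so the labile aldehyde is not held for days with an amine base; the new carbinol centre is erased in step 5.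

Step 5
Reactants: 5 methyl (5Z)-3-hydroxy-6-iodo-2-methylidenehept-5-enoate
Product: 6 methyl (2Z,5Z)-2-(bromomethyl)-6-iodohepta-2,5-dienoate
Conditions: NBS, Me2S, CH2Cl2, 0 °C → rt
Reagents that add atoms: N-bromosuccinimide, O=C1CCC(=O)N1Br
Why: Corey–Kim-type activation of the allylic alcohol followed by SN2′ attack of bromide should give the thermodynamically preferred (Z)-2-(bromomethyl)alk-2-enoate, with the C2H2 group cis to CH2Br.

Step 6
Reactants: 6 methyl (2Z,5Z)-2-(bromomethyl)-6-iodohepta-2,5-dienoate; 7 (4R)-2,2-dimethyl-1,3-dioxolane-4-carbaldehyde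
Product: 9 (4R,5S)-5-[(4R)-2,2-dimethyl-1,3-dioxolan-4-yl]-4-[(2Z)-3-iodobut-2-en-1-yl]-3-methylideneoxolan-2-one, via hydroxy ester 8 (not isolated)
Conditions: In powder, THF/H2O (1:1), rt; then CSA (cat.), CH2Cl2, rt
Reagents that add atoms: none
Why: Barbier-type indium allylation through a six-membered chair transition state, in which the allylindium (C1 substituent locked cis to CH2In by the ester) adds through its γ-carbon C1 to the Felkin–Anh face of the α-alkoxy aldehyde, so that C1/C6 should come out syn and C6/C5 anti, and the syn hydroxy ester closes to the cis-lactone; indium does not insert into the alkenyl C–I bond.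

Step 7
Reactants: 9 (4R,5S)-5-[(4R)-2,2-dimethyl-1,3-dioxolan-4-yl]-4-[(2Z)-3-iodobut-2-en-1-yl]-3-methylideneoxolan-2-one
Product: 10 (4R,5S)-5-[(4R)-2,2-dimethyl-1,3-dioxolan-4-yl]-4-[(2Z)-3-iodobut-2-en-1-yl]-3-methylideneoxolan-2-ol (both anomers)
Conditions: i-Bu2AlH (1.1 equiv), CH2Cl2, −78 °C
Reagents that add atoms: none
Why: Partial lactone reduction stops at the five-ring aluminium hemiacetal at −78 °C and gives the lactol (the masked C8 enal) without touching the alkenyl iodide or the acetonide.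

Step 8
Reactants: 10 (4R,5S)-5-[(4R)-2,2-dimethyl-1,3-dioxolan-4-yl]-4-[(2Z)-3-iodobut-2-en-1-yl]-3-methylideneoxolan-2-ol
Product: 11 (1S,2R,4S)-1-[(4R)-2,2-dimethyl-1,3-dioxolan-4-yl]-2-[(2Z)-3-iodobut-2-en-1-yl]-3-methylidenehept-6-ene-1,4-diol
Conditions: (−)-Ipc2BOMe, allylMgBr, Et2O, −78 °C → rt; then 10, −78 °C → rt; NaOH, H2O2, 0 °C → rt
Reagents that add atoms: (−)-B-allyldiisopinocampheylborane, C=CCB([C@@H]1C[C@@H]2C[C@H]([C@H]1C)C2(C)C)[C@@H]1C[C@@H]2C[C@H]([C@H]1C)C2(C)C (allyl group; made in the flask from (−)-B-methoxydiisopinocampheylborane and allylmagnesium bromide, C=CC[Mg]Br)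
Why: Brown allylboration of the open hydroxy-enal form of the lactol, in which the chair transition state with the isopinocampheyl groups derived from (+)-α-pinene delivers allyl to the Si face of the C8 aldehyde under reagent control, which should set C8 as S and frees O6–H and O8–H together.

Step 9
Reactants: 11 (1S,2R,4S)-1-[(4R)-2,2-dimethyl-1,3-dioxolan-4-yl]-2-[(2Z)-3-iodobut-2-en-1-yl]-3-methylidenehept-6-ene-1,4-diol
Product: 12 (1S,2R,4S)-1-[(4R)-2,2-dimethyl-1,3-dioxolan-4-yl]-2-[(2Z)-3-iodobut-2-en-1-yl]-7-methyl-3-methylideneoct-6-ene-1,4-diol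
Conditions: second-generation Grubbs catalyst RuCl2(=CHPh)(PCy3)(H2IMes) (5 mol %), 2-methylbut-2-ene (excess), CH2Cl2, 40 °C
Reagents that add atoms: 2-methylbut-2-ene, CC=C(C)C
Why: Olefin cross-metathesis, in which the monosubstituted terminal alkene is the only one the ruthenium carbene engages readily (C7=CH2 and the iodoalkene are hindered) and excess 2-methylbut-2-ene caps it as the prenyl end with loss of propene.

Step 10
Reactants: 12 (1S,2R,4S)-1-[(4R)-2,2-dimethyl-1,3-dioxolan-4-yl]-2-[(2Z)-3-iodobut-2-en-1-yl]-7-methyl-3-methylideneoct-6-ene-1,4-diol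
Product: 13 (1S,2R,4S)-1-[(4R)-2,2-dimethyl-1,3-dioxolan-4-yl]-2-[(2Z)-3-iodobut-2-en-1-yl]-7-methyl-3-methylideneoct-6-ene-1,4-diyl bis[(2Z)-2-methylbut-2-enoate]
Conditions: angelic acid, 2,4,6-trichlorobenzoyl chloride, Et3N, toluene, rt; then 12, toluene, 80 °C
Reagents that add atoms: angelic acid, C/C=C(/C)C(=O)O
Why: Yamaguchi-type esterification through the mixed anhydride, run without a nucleophilic amine catalyst so that the (Z)-2-methylbut-2-enoyl group should not isomerise to the (E)-isomer; O6–H and O8–H are the only free hydroxyls and both are acylated.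

Step 11
Reactants: 13 (1S,2R,4S)-1-[(4R)-2,2-dimethyl-1,3-dioxolan-4-yl]-2-[(2Z)-3-iodobut-2-en-1-yl]-7-methyl-3-methylideneoct-6-ene-1,4-diyl bis[(2Z)-2-methylbut-2-enoate]
Product: 15 (2S,3R,5S)-3-[(2Z)-3-iodobut-2-en-1-yl]-8-methyl-4-methylidene-1-oxonon-7-ene-2,5-diyl bis[(2Z)-2-methylbut-2-enoate], via diol 14 (not isolated)
Conditions: H5IO6, EtOAc, rt; used at once
Reagents that add atoms: none
Why: Periodic acid hydrolyses the terminal isopropylidene acetal and cleaves the resulting 1,2-diol in the same flask (glycol cleavage), which removes the extra glyceraldehyde carbon and unveils the C5 aldehyde under non-basic conditions that should leave C6 and the angelates intact.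

Step 12
Reactants: 15 (2S,3R,5S)-3-[(2Z)-3-iodobut-2-en-1-yl]-8-methyl-4-methylidene-1-oxonon-7-ene-2,5-diyl bis[(2Z)-2-methylbut-2-enoate]
Product: 16 (1S,6R)-2-hydroxy-3-methyl-6-[(3S)-6-methyl-3-{[(2Z)-2-methylbut-2-enoyl]oxy}hepta-1,5-dien-2-yl]cyclohex-3-en-1-yl (2Z)-2-methylbut-2-enoate (both epimers at the carbinol carbon C5)
Conditions: CrCl2 (6 equiv), NiCl2 (2 mol %), degassed DMSO, rt, high dilution (0.005 M)
Reagents that add atoms: none
Why: Zerovalent nickel (from NiCl2 and CrCl2) inserts into the C4–I bond with retention of the double-bond geometry, the alkenyl group passes to trivalent chromium, and the alkenylchromium adds to the C5 aldehyde; this is the intramolecular Nozaki–Hiyama–Kishi reaction, the closest known reaction type and an established route to 2-cycloalkenols. The six-membered ring C1–C6 closes in the 6-exo-trig mode at the carbonyl carbon with the C3=C4 double bond ending inside the ring, which only the (Z)-iodoalkene (C2 cis to iodine) allows. In one operation the step makes the bond beside the future fully substituted C4, the only ring of the target, and the allylic alcohol (C5–OH next to C3=C4) from which C5, C4 and C3 are then set. C5 is the one new stereocentre and is deliberately left uncontrolled: a chair-like transition state with the C1 side chain equatorial and the forming C5–O bond anti to the axial C6–O bond should favour the epimer with O5 trans to O6, the competing one gives the cis epimer, and both converge in step 13. What the step needs is chemoselectivity for the alkenyl iodide/aldehyde pair beside two conjugated esters, an allylic ester and three further alkenes, which this chromium chemistry is known to give, and an intact C6 centre in the α-acyloxy aldehyde, which the neutral, non-enolising medium should secure. High dilution is used so that ring closure outruns intermolecular addition.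

Step 13
Reactants: 16 (1S,6R)-2-hydroxy-3-methyl-6-[(3S)-6-methyl-3-{[(2Z)-2-methylbut-2-enoyl]oxy}hepta-1,5-dien-2-yl]cyclohex-3-en-1-yl (2Z)-2-methylbut-2-enoate (epimer mixture)
Product: 17 (1S,6R)-3-methyl-2-oxo-6-[(3S)-6-methyl-3-{[(2Z)-2-methylbut-2-enoyl]oxy}hepta-1,5-dien-2-yl]cyclohex-3-en-1-yl (2Z)-2-methylbut-2-enoate
Conditions: Dess–Martin periodinane, pyridine, CH2Cl2, 0 °C → rt
Reagents that add atoms: none
Why: Dess–Martin oxidation converts both C5 epimers of the allylic alcohol into one carvone-type enone under buffered conditions that should not enolise C6.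

Step 14
Reactants: 17 (1S,6R)-3-methyl-2-oxo-6-[(3S)-6-methyl-3-{[(2Z)-2-methylbut-2-enoyl]oxy}hepta-1,5-dien-2-yl]cyclohex-3-en-1-yl (2Z)-2-methylbut-2-enoate
Product: 18 (1S,2R,6R)-2-hydroxy-3-methyl-6-[(3S)-6-methyl-3-{[(2Z)-2-methylbut-2-enoyl]oxy}hepta-1,5-dien-2-yl]cyclohex-3-en-1-yl (2Z)-2-methylbut-2-enoate
Conditions: NaBH4, CeCl3·7H2O, MeOH, −78 °C
Reagents that add atoms: none
Why: Luche 1,2-reduction, in which the C6 angelate is axial when the C1 side chain is equatorial and hydride adds to C5 anti to that axial C–O bond (Felkin–Anh, axial attack), which should give the equatorial C5–OH cis to O6 and to the C1 side chain, as carvone gives cis-carveol.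

Step 15
Reactants: 18 (1S,2R,6R)-2-hydroxy-3-methyl-6-[(3S)-6-methyl-3-{[(2Z)-2-methylbut-2-enoyl]oxy}hepta-1,5-dien-2-yl]cyclohex-3-en-1-yl (2Z)-2-methylbut-2-enoate
Product: 19 (1S,2S,3S,4R,6R)-2-hydroxy-1-methyl-4-[(3S)-6-methyl-3-{[(2Z)-2-methylbut-2-enoyl]oxy}hepta-1,5-dien-2-yl]-7-oxabicyclo[4.1.0]heptan-3-yl (2Z)-2-methylbut-2-enoate
Conditions: VO(acac)2 (5 mol %), t-BuOOH, CH2Cl2, 0 °C → rt
Reagents that add atoms: tert-butyl hydroperoxide, CC(C)(C)OO
Why: Hydroxyl-directed epoxidation, in which the vanadate ester of the allylic C5–OH delivers oxygen to the same face of C3=C4 (epoxide oxygen cis to O5) and the allylic alcohol reacts far faster than the remote prenyl alkene or the electron-poor alkenes.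

Step 16
Reactants: 19 (1S,2S,3S,4R,6R)-2-hydroxy-1-methyl-4-[(3S)-6-methyl-3-{[(2Z)-2-methylbut-2-enoyl]oxy}hepta-1,5-dien-2-yl]-7-oxabicyclo[4.1.0]heptan-3-yl (2Z)-2-methylbut-2-enoate
Product: 20 (1S,2S,3S,4S,6R)-4-chloro-2,3-dihydroxy-3-methyl-6-[(3S)-6-methyl-3-{[(2Z)-2-methylbut-2-enoyl]oxy}hepta-1,5-dien-2-yl]cyclohexyl (2Z)-2-methylbut-2-enoate
Conditions: ClTi(OiPr)3, CH2Cl2, 0 °C → rt
Reagents that add atoms: chlorotitanium triisopropoxide, CC(C)O[Ti](Cl)(OC(C)C)OC(C)C
Why: Titanium-assisted opening of a 2,3-epoxy alcohol, in which the metal bound to O5 and the epoxide oxygen delivers chloride to C3 (the carbon remote from the carbinol) with inversion; this is also the trans-diaxial (Fürst–Plattner) opening of the half-chair with the side chain equatorial, so C3–Cl trans to the tertiary C4–OH should result.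

Step 17
Reactants: 20 (1S,2S,3S,4S,6R)-4-chloro-2,3-dihydroxy-3-methyl-6-[(3S)-6-methyl-3-{[(2Z)-2-methylbut-2-enoyl]oxy}hepta-1,5-dien-2-yl]cyclohexyl (2Z)-2-methylbut-2-enoate
Product: 21 (1S,2S,3S,4S,6R)-2-(acetyloxy)-4-chloro-3-hydroxy-3-methyl-6-[(3S)-6-methyl-3-{[(2Z)-2-methylbut-2-enoyl]oxy}hepta-1,5-dien-2-yl]cyclohexyl (2Z)-2-methylbut-2-enoate
Conditions: Ac2O, pyridine, DMAP (cat.), CH2Cl2, 0 °C
Reagents that add atoms: acetic anhydride, CC(=O)OC(C)=O
Why: Acetylation under nucleophilic catalysis acylates the only secondary hydroxyl (C5–OH), while the tertiary C4–OH does not react and the mild base should leave the chlorohydrin closed to epoxide formation.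

Step 18
Reactants: 21 (1S,2S,3S,4S,6R)-2-(acetyloxy)-4-chloro-3-hydroxy-3-methyl-6-[(3S)-6-methyl-3-{[(2Z)-2-methylbut-2-enoyl]oxy}hepta-1,5-dien-2-yl]cyclohexyl (2Z)-2-methylbut-2-enoate
Product: 22 (1S,2S,3S,4S,6R)-2-(acetyloxy)-4-chloro-3-hydroxy-3-methyl-6-[(3S,5R)-5,6-dihydroxy-6-methyl-3-{[(2Z)-2-methylbut-2-enoyl]oxy}hept-1-en-2-yl]cyclohexyl (2Z)-2-methylbut-2-enoate (CNP0223769.1)
Conditions: OsO4 (1.1 equiv), (DHQD)2PHAL (1.2 equiv), toluene, −78 °C; then aq. NaHSO3, THF, rt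
Reagents that add atoms: osmium tetroxide, O=[Os](=O)(=O)=O
Why: Sharpless asymmetric dihydroxylation in its stoichiometric, ligand-accelerated form, in which the phthalazine-linked dihydroquinidine ligand directs osmylation to the face of the trisubstituted prenyl alkene that gives 10R (reagent control), the electron-rich prenyl alkene reacts before the hindered C7=CH2 and the conjugated ester alkenes, and the base-free reductive work-up spares the chlorohydrin and the esters.

**Compound list**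

1 | 3-[(tert-butyldimethylsilyl)oxy]propanal | O=CCCO[Si](C)(C)C(C)(C)C | starting material
2 | tert-butyl{[(3Z)-4-iodopent-3-en-1-yl]oxy}dimethylsilane | C/C(I)=C/CCO[Si](C)(C)C(C)(C)C | intermediate
3 | (3Z)-4-iodopent-3-en-1-ol | C/C(I)=C/CCO | intermediate
4 | (3Z)-4-iodopent-3-enal | C/C(I)=C/CC=O | intermediate
5 | methyl (5Z)-3-hydroxy-6-iodo-2-methylidenehept-5-enoate (racemic) | C=C(C(=O)OC)C(O)C/C=C(/C)I | intermediate
6 | methyl (2Z,5Z)-2-(bromomethyl)-6-iodohepta-2,5-dienoate | BrC/C(C(=O)OC)=C\C/C=C(/C)I | intermediate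
7 | (4R)-2,2-dimethyl-1,3-dioxolane-4-carbaldehyde | O=C[C@H]1COC(C)(C)O1 | starting material
8 | methyl (3R,5Z)-3-{(S)-[(4R)-2,2-dimethyl-1,3-dioxolan-4-yl](hydroxy)methyl}-6-iodo-2-methylidenehept-5-enoate | C=C(C(=O)OC)[C@@H](C/C=C(/C)I)[C@H](O)[C@H]1COC(C)(C)O1 | intermediate (not isolated)
9 | (4R,5S)-5-[(4R)-2,2-dimethyl-1,3-dioxolan-4-yl]-4-[(2Z)-3-iodobut-2-en-1-yl]-3-methylideneoxolan-2-one | C=C1[C@@H](C/C=C(/C)I)[C@H](OC1=O)[C@H]2COC(C)(C)O2 | intermediate
10 | (4R,5S)-5-[(4R)-2,2-dimethyl-1,3-dioxolan-4-yl]-4-[(2Z)-3-iodobut-2-en-1-yl]-3-methylideneoxolan-2-ol (both anomers) | C=C1[C@@H](C/C=C(/C)I)[C@H](OC1O)[C@H]2COC(C)(C)O2 | intermediate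
11 | (1S,2R,4S)-1-[(4R)-2,2-dimethyl-1,3-dioxolan-4-yl]-2-[(2Z)-3-iodobut-2-en-1-yl]-3-methylidenehept-6-ene-1,4-diol | C=CC[C@H](O)C(=C)[C@@H](C/C=C(/C)I)[C@H](O)[C@H]1COC(C)(C)O1 | intermediate
12 | (1S,2R,4S)-1-[(4R)-2,2-dimethyl-1,3-dioxolan-4-yl]-2-[(2Z)-3-iodobut-2-en-1-yl]-7-methyl-3-methylideneoct-6-ene-1,4-diol | CC(C)=CC[C@H](O)C(=C)[C@@H](C/C=C(/C)I)[C@H](O)[C@H]1COC(C)(C)O1 | intermediate
13 | (1S,2R,4S)-1-[(4R)-2,2-dimethyl-1,3-dioxolan-4-yl]-2-[(2Z)-3-iodobut-2-en-1-yl]-7-methyl-3-methylideneoct-6-ene-1,4-diyl bis[(2Z)-2-methylbut-2-enoate] | CC(C)=CC[C@H](OC(=O)/C(C)=C\C)C(=C)[C@@H](C/C=C(/C)I)[C@H](OC(=O)/C(C)=C\C)[C@H]1COC(C)(C)O1 | intermediate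
14 | (2R,3S,4R,6S)-1,2-dihydroxy-4-[(2Z)-3-iodobut-2-en-1-yl]-9-methyl-5-methylidenedec-8-ene-3,6-diyl bis[(2Z)-2-methylbut-2-enoate] | CC(C)=CC[C@H](OC(=O)/C(C)=C\C)C(=C)[C@@H](C/C=C(/C)I)[C@H](OC(=O)/C(C)=C\C)[C@H](O)CO | intermediate (not isolated)
15 | (2S,3R,5S)-3-[(2Z)-3-iodobut-2-en-1-yl]-8-methyl-4-methylidene-1-oxonon-7-ene-2,5-diyl bis[(2Z)-2-methylbut-2-enoate] | CC(C)=CC[C@H](OC(=O)/C(C)=C\C)C(=C)[C@@H](C/C=C(/C)I)[C@H](OC(=O)/C(C)=C\C)C=O | intermediate
16 | (1S,6R)-2-hydroxy-3-methyl-6-[(3S)-6-methyl-3-{[(2Z)-2-methylbut-2-enoyl]oxy}hepta-1,5-dien-2-yl]cyclohex-3-en-1-yl (2Z)-2-methylbut-2-enoate (both epimers at C2 of this name, C5 of the locant scheme) | C=C([C@H](CC=C(C)C)OC(=O)/C(C)=C\C)[C@H]1CC=C(C)C(O)[C@H]1OC(=O)/C(C)=C\C | intermediate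
17 | (1S,6R)-3-methyl-2-oxo-6-[(3S)-6-methyl-3-{[(2Z)-2-methylbut-2-enoyl]oxy}hepta-1,5-dien-2-yl]cyclohex-3-en-1-yl (2Z)-2-methylbut-2-enoate | C=C([C@H](CC=C(C)C)OC(=O)/C(C)=C\C)[C@H]1CC=C(C)C(=O)[C@H]1OC(=O)/C(C)=C\C | intermediate
18 | (1S,2R,6R)-2-hydroxy-3-methyl-6-[(3S)-6-methyl-3-{[(2Z)-2-methylbut-2-enoyl]oxy}hepta-1,5-dien-2-yl]cyclohex-3-en-1-yl (2Z)-2-methylbut-2-enoate | C=C([C@H](CC=C(C)C)OC(=O)/C(C)=C\C)[C@H]1CC=C(C)[C@@H](O)[C@H]1OC(=O)/C(C)=C\C | intermediate
19 | (1S,2S,3S,4R,6R)-2-hydroxy-1-methyl-4-[(3S)-6-methyl-3-{[(2Z)-2-methylbut-2-enoyl]oxy}hepta-1,5-dien-2-yl]-7-oxabicyclo[4.1.0]heptan-3-yl (2Z)-2-methylbut-2-enoate | C=C([C@H](CC=C(C)C)OC(=O)/C(C)=C\C)[C@H]1C[C@H]2O[C@@]2(C)[C@@H](O)[C@H]1OC(=O)/C(C)=C\C | intermediate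
20 | (1S,2S,3S,4S,6R)-4-chloro-2,3-dihydroxy-3-methyl-6-[(3S)-6-methyl-3-{[(2Z)-2-methylbut-2-enoyl]oxy}hepta-1,5-dien-2-yl]cyclohexyl (2Z)-2-methylbut-2-enoate | C=C([C@H](CC=C(C)C)OC(=O)/C(C)=C\C)[C@H]1C[C@H](Cl)[C@@](C)(O)[C@@H](O)[C@H]1OC(=O)/C(C)=C\C | intermediate
21 | (1S,2S,3S,4S,6R)-2-(acetyloxy)-4-chloro-3-hydroxy-3-methyl-6-[(3S)-6-methyl-3-{[(2Z)-2-methylbut-2-enoyl]oxy}hepta-1,5-dien-2-yl]cyclohexyl (2Z)-2-methylbut-2-enoate | C=C([C@H](CC=C(C)C)OC(=O)/C(C)=C\C)[C@H]1C[C@H](Cl)[C@@](C)(O)[C@@H](OC(C)=O)[C@H]1OC(=O)/C(C)=C\C | intermediate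
22 | (1S,2S,3S,4S,6R)-2-(acetyloxy)-4-chloro-3-hydroxy-3-methyl-6-[(3S,5R)-5,6-dihydroxy-6-methyl-3-{[(2Z)-2-methylbut-2-enoyl]oxy}hept-1-en-2-yl]cyclohexyl (2Z)-2-methylbut-2-enoate (CNP0223769.1) | C=C([C@H](C[C@@H](O)C(C)(C)O)OC(=O)/C(C)=C\C)[C@H]1C[C@H](Cl)[C@@](C)(O)[C@@H](OC(C)=O)[C@H]1OC(=O)/C(C)=C\C | target

**Step count and risks**

Total step count: 18. Longest linear sequence: 18 steps (1 → 22); aldehyde 7 and the small reagents are bought.

Steps most likely to fail:

1. Step 12 (key step). The α-angeloyloxy aldehyde may enolise and lose the C6 configuration, the C6 angeloyl group may shift to the new C5 alkoxide, or the alkenylchromium may be protonated before it closes the ring. Fallback, setting out from diol 12 and coming back at enone 17: the ring is closed before the angelates are in place. Diol 12 is silylated (TBSOTf, 2,6-lutidine, CH2Cl2) to the bis(silyl ether) F1. Periodic acid in EtOAc gives, by way of the diol F2, the α-silyloxy aldehyde F3, the robust classical substrate for this cyclisation. The same CrCl2/NiCl2 closure gives the cyclohexenols F4, and Dess–Martin oxidation gives the enone F5. HF·pyridine removes both silyl groups to give the dihydroxy enone F6, and double angeloylation as in step 10 returns to 17.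

2. Step 10. The activated (Z)-acid may isomerise to the (E)-acid, or the hindered O6–H may resist acylation by the mixed anhydride. Fallback, setting out from diol 12 and coming back at 13: the (Z)-double bonds are built on the ester. Diol 12 is esterified (DCC, DMAP, CH2Cl2) with 2-[bis(2,2,2-trifluoroethoxy)phosphoryl]propanoic acid to the bis(phosphonate) F7. A twofold Still–Gennari olefination with acetaldehyde (KHMDS, 18-crown-6, THF, −78 °C) should then form both (Z)-2-methylbut-2-enoates and return to 13.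

3. Step 4. The β,γ-double bond of aldehyde 4 may migrate into conjugation, and the material then decompose, before the C–C bond is formed. Fallback, setting out from aldehyde 4 and coming back at 5: the acrylate unit is brought in as a saturated ester enolate at −78 °C. The lithium enolate of methyl 3-(dimethylamino)propanoate (LDA, THF, −78 °C) adds to 4 to give the amino aldol F8. Oxidation with mCPBA gives the N-oxide F9, which should undergo Cope elimination on warming to rt and return to 5.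

Further compounds
F1 | step 12 | (4R)-4-[(1S,2R,4S)-1,4-bis{[tert-butyl(dimethyl)silyl]oxy}-2-[(2Z)-3-iodobut-2-en-1-yl]-7-methyl-3-methylideneoct-6-en-1-yl]-2,2-dimethyl-1,3-dioxolane | CC(C)=CC[C@H](O[Si](C)(C)C(C)(C)C)C(=C)[C@@H](C/C=C(/C)I)[C@H](O[Si](C)(C)C(C)(C)C)[C@H]1COC(C)(C)O1
F2 | step 12 | (2R,3S,4R,6S)-3,6-bis{[tert-butyl(dimethyl)silyl]oxy}-4-[(2Z)-3-iodobut-2-en-1-yl]-9-methyl-5-methylidenedec-8-ene-1,2-diol | CC(C)=CC[C@H](O[Si](C)(C)C(C)(C)C)C(=C)[C@@H](C/C=C(/C)I)[C@H](O[Si](C)(C)C(C)(C)C)[C@H](O)CO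
F3 | step 12 | (2S,3R,5S)-2,5-bis{[tert-butyl(dimethyl)silyl]oxy}-3-[(2Z)-3-iodobut-2-en-1-yl]-8-methyl-4-methylidenenon-7-enal | CC(C)=CC[C@H](O[Si](C)(C)C(C)(C)C)C(=C)[C@@H](C/C=C(/C)I)[C@H](O[Si](C)(C)C(C)(C)C)C=O
F4 | step 12 | (5R,6S)-6-{[tert-butyl(dimethyl)silyl]oxy}-5-[(3S)-3-{[tert-butyl(dimethyl)silyl]oxy}-6-methylhepta-1,5-dien-2-yl]-2-methylcyclohex-2-en-1-ol (both C1 epimers) | C=C([C@H](CC=C(C)C)O[Si](C)(C)C(C)(C)C)[C@H]1CC=C(C)C(O)[C@H]1O[Si](C)(C)C(C)(C)C
F5 | step 12 | (5R,6S)-6-{[tert-butyl(dimethyl)silyl]oxy}-5-[(3S)-3-{[tert-butyl(dimethyl)silyl]oxy}-6-methylhepta-1,5-dien-2-yl]-2-methylcyclohex-2-en-1-one | C=C([C@H](CC=C(C)C)O[Si](C)(C)C(C)(C)C)[C@H]1CC=C(C)C(=O)[C@H]1O[Si](C)(C)C(C)(C)C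
F6 | step 12 | (5R,6S)-6-hydroxy-5-[(3S)-3-hydroxy-6-methylhepta-1,5-dien-2-yl]-2-methylcyclohex-2-en-1-one | C=C([C@H](CC=C(C)C)O)[C@H]1CC=C(C)C(=O)[C@H]1O
F7 | step 10 | (1S,2R,4S)-1-[(4R)-2,2-dimethyl-1,3-dioxolan-4-yl]-2-[(2Z)-3-iodobut-2-en-1-yl]-7-methyl-3-methylideneoct-6-ene-1,4-diyl bis{2-[bis(2,2,2-trifluoroethoxy)phosphoryl]propanoate} (epimers at the phosphonate-bearing carbons) | CC(C)=CC[C@H](OC(=O)C(C)P(=O)(OCC(F)(F)F)OCC(F)(F)F)C(=C)[C@@H](C/C=C(/C)I)[C@H](OC(=O)C(C)P(=O)(OCC(F)(F)F)OCC(F)(F)F)[C@H]1COC(C)(C)O1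
F8 | step 4 | methyl (5Z)-2-[(dimethylamino)methyl]-3-hydroxy-6-iodohept-5-enoate (racemic diastereomers) | CN(C)CC(C(=O)OC)C(O)C/C=C(/C)I
F9 | step 4 | methyl (5Z)-2-[(dimethyloxidoazaniumyl)methyl]-3-hydroxy-6-iodohept-5-enoate (N-oxide of F8) | C[N+](C)([O-])CC(C(=O)OC)C(O)C/C=C(/C)I
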